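Retrosynthesis (labdane numbering; ring A = C1–C5 and C10, ring B = C5–C10):
1. The C15 acid comes from selective saponification of the unhindered ester of the 15,18-dimethyl diester; the C3 methylene comes from deoxygenation of a 3-oxo diester.
2. The 3-oxo decalin is cut at C4–C5 and C9–C10 to an acyclic (E)-alkene/allylsilane β-keto ester; one amine-catalysed oxidative bicyclisation closes ring A first, then ring B, sets C4, C5, C9 and C10 and leaves the C8=C17 methylidene.
3. The β-keto ester is cut at C1–C2 (acetoacetate dianion + allylic bromide) and at C4–CH3 (enolate methylation).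
4. The allylsilane is cut at C8–C17 and C9–C11: syn-carbocupration of an enynol with a (trimethylsilyl)methylcopper reagent, then alkylation with a chiral iodo ester.
5. The iodo ester (C11–C15, stereocentre C13) comes from organocatalytic desymmetrisation of 3-methylglutaric anhydride; the enynol comes from pent-4-yn-1-ol by oxidation/Wittig/reduction.

Assumption: the senses of induction in steps 1 and 9 are assigned by analogy with the closest catalysed reactions; if either proves opposite, the pseudo-enantiomeric alkaloid (DHQD)2AQN or the enantiomeric diamine is used with no other change.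

Step 1
Reactants: 1 3-methylglutaric anhydride
Product: 2 (3R)-5-methoxy-3-methyl-5-oxopentanoic acid
Conditions: (DHQ)2AQN (10 mol%), MeOH (10 equiv), Et2O, −40 °C
Reagents that add atoms: methanol (CO)
Why: Organocatalytic desymmetrising alcoholysis of a prochiral anhydride, in which the bis-cinchona alkaloid acts as a chiral general base and directs methanol to one enantiotopic carbonyl, setting C13 (R) as the first stereocentre.

Step 2
Reactants: 2 (3R)-5-methoxy-3-methyl-5-oxopentanoic acid
Product: 3 methyl (3R)-5-hydroxy-3-methylpentanoate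
Conditions: BH3·SMe2, THF, 0 °C → rt; MeOH quench
Reagents that add atoms: none
Why: Chemoselective borane reduction of the carboxylic acid (via the acyloxyborane) in the presence of the methyl ester, which does not touch C13.

Step 3
Reactants: 3 methyl (3R)-5-hydroxy-3-methylpentanoate
Product: 4 methyl (3S)-5-iodo-3-methylpentanoate
Conditions: PPh3, NIS, CH2Cl2, 0 °C → rt
Reagents that add atoms: N-iodosuccinimide (O=C1CCC(=O)N1I)
Why: Appel-type iodination (alkoxyphosphonium, then SN2 by iodide at the primary carbon), run at once because 3 lactonises on standing; the label of C13 changes to S only because iodine outranks the ester branch.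

Step 4
Reactants: 5 pent-4-yn-1-ol; 6 ethyl 2-(triphenylphosphoranylidene)propanoate
Product: 8 ethyl (2E)-2-methylhept-2-en-6-ynoate, via pent-4-ynal 7 (not isolated)
Conditions: IBX (1.3 equiv), DMSO, rt, ylide 6 present from the start
Reagents that add atoms: none
Why: Tandem alcohol oxidation/Wittig olefination, in which the volatile aldehyde is trapped as it forms by the stabilised α-methyl ylide, which is (E)-selective for the trisubstituted enoate.

Step 5
Reactants: 8 ethyl (2E)-2-methylhept-2-en-6-ynoate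
Product: 9 (2E)-2-methylhept-2-en-6-yn-1-ol
Conditions: iBu2AlH (2.2 equiv), CH2Cl2, −78 °C; aq. KNaC4H4O6
Reagents that add atoms: none
Why: 1,2-Reduction of the conjugated ester by the aluminium hydride to the allylic alcohol, with the (E)-alkene and the terminal alkyne unchanged at −78 °C.

Step 6
Reactants: 9 (2E)-2-methylhept-2-en-6-yn-1-ol; 4 methyl (3S)-5-iodo-3-methylpentanoate
Product: 12 methyl (3R,6Z,10E)-12-hydroxy-3,11-dimethyl-7-[(trimethylsilyl)methyl]dodeca-6,10-dienoate, via magnesium alkoxide 10 (not isolated), via alkenylcopper 11 (not isolated)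
Conditions: iPrMgCl (1.0 equiv), THF, −20 °C; TMSCH2MgCl/CuBr·SMe2 (1.5 equiv), Et2O, −35 → −10 °C; then 4, HMPA, P(OEt)3, −10 °C → rt; aq. NH4Cl
Reagents that add atoms: (trimethylsilyl)methylmagnesium chloride (C[Si](C)(C)C[Mg]Cl)
Why: Normant syn-carbocupration puts CH2SiMe3 on the internal and copper on the terminal alkyne carbon on the same face, and SN2 alkylation of the alkenylcopper by the primary iodide with retention gives the allylsilane with C7 and C11 trans (6Z), the geometry that later places the side chain equatorial on ring B.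

Step 7
Reactants: 12 methyl (3R,6Z,10E)-12-hydroxy-3,11-dimethyl-7-[(trimethylsilyl)methyl]dodeca-6,10-dienoate
Product: 13 methyl (3R,6Z,10E)-12-bromo-3,11-dimethyl-7-[(trimethylsilyl)methyl]dodeca-6,10-dienoate
Conditions: CBr4, PPh3, 2,6-lutidine, CH2Cl2, −20 → 0 °C
Reagents that add atoms: carbon tetrabromide (BrC(Br)(Br)Br)
Why: Appel bromination of the primary allylic alcohol (SN2 on the alkoxyphosphonium salt) under buffered neutral conditions that spare the acid-sensitive allylsilane and the ester.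

Step 8
Reactants: 13 methyl (3R,6Z,10E)-12-bromo-3,11-dimethyl-7-[(trimethylsilyl)methyl]dodeca-6,10-dienoate; 14 methyl acetoacetate
Product: 17 dimethyl (2RS,6E,10Z,14R)-2,6,14-trimethyl-3-oxo-10-[(trimethylsilyl)methyl]hexadeca-6,10-dienedioate, via acetoacetate dianion 15 (not isolated), via alkylated keto ester enolate 16 (not isolated)
Conditions: 14, NaH then nBuLi, THF, 0 °C; 13, 0 °C; then MeI, DMPU, 0 °C → rt
Reagents that add atoms: iodomethane ([CH3]I)
Why: Weiler-type acetoacetate dianion alkylation, in which the more reactive γ-carbanion displaces the allylic bromide (SN2) and the remaining stabilised enolate is C-methylated in the same flask; C4 forms as a mixture, which is irrelevant because it becomes planar in step 9.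

Step 9
Reactants: 17 dimethyl (2RS,6E,10Z,14R)-2,6,14-trimethyl-3-oxo-10-[(trimethylsilyl)methyl]hexadeca-6,10-dienedioate
Product: 20 dimethyl (13R)-3-oxolabd-8(17)-ene-15,18-dioate (4α-CO2Me, 4β-CH3, 5α-H, 9α-H, 10β-CH3; 4S,5R,9S,10R), via enamino ester 18 (not isolated), via ketimine 19 (not isolated)
Conditions: (S)-tBuCH(NH2)CH2NEt2·TfOH (20 mol%), (4-BrC6H4)3N (10 mol%), nBu4NOTf (0.1 mol/L), MeOH (5 equiv), MeCN/HFIP 4:1, RVC anode/graphite cathode, undivided cell, 2 mA, 2.2 F/mol, 0 °C; aq. NaHCO3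
Reagents that add atoms: none
Why: Proposed new method: enantioselective amine-catalysed oxidative (SOMO-type) polyene bicyclisation of an α-methyl β-keto ester. The primary amine condenses with the C3 ketone to the (Z)-enamino ester 18, whose N–H···O=C(OMe) hydrogen bond holds the ester syn to nitrogen, so the ester is anti to C2 and the C4 methyl syn to C2. Mediated anodic one-electron oxidation at about +1.0 volt against SCE (below the alkenes and the allylsilane; the tertiary amine of the catalyst is masked as its ammonium triflate) gives an electrophilic enamine radical cation. C5 of the (E)-alkene attacks the Si face of C4, anti to the tert-butyl group, through a chair (CO2Me equatorial/α, CH3 axial/β, H5 α trans to the C10 methyl). The tertiary C10 radical, or its cation after a second oxidation, closes ring B on the allylsilane through a second chair (C11 equatorial, H9 α). Oxidation of the β-silyl radical and loss of the silyl group to methanol leaves only the exocyclic C8=C17 alkene, and hydrolysis of 19 returns the catalyst. The closest known reactions are the imidazolidinone organo-SOMO polyene cyclisation and SOMO allylation of aldehydes with allylsilanes, chiral primary-amine enamine catalysis of α-substituted β-keto esters (quaternary centres), and the racemic Mn(OAc)3/Cu(OAc)2 oxidative polyene cyclisation of β-keto esters, which gives the opposite C4 epimer.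

Step 10
Reactants: 20 dimethyl (13R)-3-oxolabd-8(17)-ene-15,18-dioate
Product: 21 dimethyl (13R)-3-[2-(4-methylbenzenesulfonyl)hydrazinylidene]labd-8(17)-ene-15,18-dioate
Conditions: TsNHNH2, MeOH, 50 °C
Reagents that add atoms: p-toluenesulfonohydrazide (Cc1ccc(cc1)S(=O)(=O)NN)
Why: Condensation of the C3 ketone with tosylhydrazide to the tosylhydrazone under neutral conditions that leave the exocyclic alkene, both esters and the quaternary C4 untouched.

Step 11
Reactants: 21 dimethyl (13R)-3-[2-(4-methylbenzenesulfonyl)hydrazinylidene]labd-8(17)-ene-15,18-dioate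
Product: 22 dimethyl (13R)-labd-8(17)-ene-15,18-dioate (4R,5R,9S,10R)
Conditions: catecholborane, CHCl3, 0 °C; NaOAc·3H2O, 60 °C
Reagents that add atoms: none
Why: Kabalka reduction (a mild Caglioti/Wolff–Kishner-type deoxygenation), in which catecholborane reduces the hydrazone, acetate-induced loss of sulfinate gives a diazene that extrudes N2, and C3 becomes CH2 without acid or strong base.

Step 12
Reactants: 22 dimethyl (13R)-labd-8(17)-ene-15,18-dioate
Product: 23 (3R)-5-[(1S,4aR,5R,8aR)-5-(methoxycarbonyl)-5,8a-dimethyl-2-methylidenedecahydronaphthalen-1-yl]-3-methylpentanoic acid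
Conditions: LiOH·H2O (1.5 equiv), THF/MeOH/H2O 3:1:1, rt; 1 N HCl to pH 3, 0 °C
Reagents that add atoms: lithium hydroxide ([Li+].[OH-])
Why: Chemoselective saponification, in which hydroxide attacks the unhindered C15 ester while the C18 ester on the quaternary, neopentyl C4 is inert at room temperature, and the brief cold acidification does not isomerise the 8(17)-alkene.

Compound list
1 | 3-methylglutaric anhydride (4-methyloxane-2,6-dione) | CC1CC(=O)OC(=O)C1 | starting material
2 | (3R)-5-methoxy-3-methyl-5-oxopentanoic acid | OC(=O)C[C@@H](C)CC(=O)OC | intermediate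
3 | methyl (3R)-5-hydroxy-3-methylpentanoate | OCC[C@@H](C)CC(=O)OC | intermediate
4 | methyl (3S)-5-iodo-3-methylpentanoate | ICC[C@@H](C)CC(=O)OC | intermediate
5 | pent-4-yn-1-ol | C#CCCCO | starting material
6 | ethyl 2-(triphenylphosphoranylidene)propanoate | CCOC(=O)C(C)=P(c1ccccc1)(c1ccccc1)c1ccccc1 | starting material
7 | pent-4-ynal (not isolated) | C#CCCC=O | intermediate
8 | ethyl (2E)-2-methylhept-2-en-6-ynoate | C#CCC/C=C(\C)C(=O)OCC | intermediate
9 | (2E)-2-methylhept-2-en-6-yn-1-ol | C#CCC/C=C(\C)CO | intermediate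
10 | chloromagnesium (2E)-2-methylhept-2-en-6-yn-1-olate (not isolated) | C#CCC/C=C(\C)CO[Mg]Cl | intermediate
11 | [(1Z,5E)-7-(chloromagnesiooxy)-6-methyl-2-[(trimethylsilyl)methyl]hepta-1,5-dien-1-yl]copper (not isolated; Cu cis to CH2SiMe3) | Cl[Mg]OC/C(C)=C/CC/C(C[Si](C)(C)C)=C/[Cu] | intermediate
12 | methyl (3R,6Z,10E)-12-hydroxy-3,11-dimethyl-7-[(trimethylsilyl)methyl]dodeca-6,10-dienoate | OC/C(C)=C/CC/C(C[Si](C)(C)C)=C/CC[C@@H](C)CC(=O)OC | intermediate
13 | methyl (3R,6Z,10E)-12-bromo-3,11-dimethyl-7-[(trimethylsilyl)methyl]dodeca-6,10-dienoate | BrC/C(C)=C/CC/C(C[Si](C)(C)C)=C/CC[C@@H](C)CC(=O)OC | intermediate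
14 | methyl acetoacetate | CC(=O)CC(=O)OC | starting material
15 | sodium lithium dianion of methyl acetoacetate (not isolated) | [Na+].[Li+].[CH2-]C(=O)[CH-]C(=O)OC | intermediate
16 | dimethyl (6E,10Z,14R)-6,14-dimethyl-3-oxo-10-[(trimethylsilyl)methyl]hexadeca-6,10-dienedioate (present as its enolate; not isolated) | COC(=O)CC(=O)CC/C(C)=C/CC/C(C[Si](C)(C)C)=C/CC[C@@H](C)CC(=O)OC | intermediate
17 | dimethyl (2RS,6E,10Z,14R)-2,6,14-trimethyl-3-oxo-10-[(trimethylsilyl)methyl]hexadeca-6,10-dienedioate (both C2 epimers) | COC(=O)C(C)C(=O)CC/C(C)=C/CC/C(C[Si](C)(C)C)=C/CC[C@@H](C)CC(=O)OC | intermediate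
18 | (2Z)-enamino ester of 17 with (S)-1-(diethylamino)-3,3-dimethylbutan-2-amine at C3, ester syn to N–H (not isolated) | COC(=O)/C(C)=C(\N[C@H](CN(CC)CC)C(C)(C)C)CC/C(C)=C/CC/C(C[Si](C)(C)C)=C/CC[C@@H](C)CC(=O)OC | intermediate
19 | C3 ketimine of 20 with the same (S)-diamine (not isolated) | C=C1CC[C@@H]2[C@](C)(CCC(=N[C@H](CN(CC)CC)C(C)(C)C)[C@@]2(C)C(=O)OC)[C@H]1CC[C@@H](C)CC(=O)OC | intermediate
20 | dimethyl (4S,5R,9S,10R,13R)-3-oxolabd-8(17)-ene-15,18-dioate (trans-decalin, 4α-CO2Me, 4β-CH3, side chain β at C9) | C=C1CC[C@@H]2[C@](C)(CCC(=O)[C@@]2(C)C(=O)OC)[C@H]1CC[C@@H](C)CC(=O)OC | intermediate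
21 | C3 tosylhydrazone of 20 | C=C1CC[C@@H]2[C@](C)(CCC(=NNS(=O)(=O)c3ccc(C)cc3)[C@@]2(C)C(=O)OC)[C@H]1CC[C@@H](C)CC(=O)OC | intermediate
22 | dimethyl (4R,5R,9S,10R,13R)-labd-8(17)-ene-15,18-dioate | C=C1CC[C@@H]2[C@](C)(CCC[C@@]2(C)C(=O)OC)[C@H]1CC[C@@H](C)CC(=O)OC | intermediate
23 | (3R)-5-[(1S,4aR,5R,8aR)-5-(methoxycarbonyl)-5,8a-dimethyl-2-methylidenedecahydronaphthalen-1-yl]-3-methylpentanoic acid | C=C1CC[C@@H]2[C@](C)(CCC[C@@]2(C)C(=O)OC)[C@H]1CC[C@@H](C)CC(=O)O | target

Total step count: 12. Longest linear sequence: 10 steps (steps 1–3 and 6–12, from 1 to 23); the alkyne branch (steps 4–5) joins at step 6.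

Steps most likely to fail

Step 9 (the proposed new reaction). It may fail through competing oxidation of the allylsilane, a racemic background pathway, or formation of the 4-epimer. The fallback sets out from 13 and comes back at 22, using an epoxide-initiated cyclisation in which the (E)-alkene geometry fixes C4. Alkylate 13 with lithiated acetaldehyde N-tert-butylimine (LiN(iPr)2, THF, −78 °C) to imine F5 and hydrolyse on work-up (aq. tartaric acid) to aldehyde F6. Wittig olefination with 2-(triphenylphosphoranylidene)propanal gives (E)-enal F7, and Luche reduction (NaBH4, CeCl3·7H2O, MeOH) gives allylic alcohol F8. Sharpless epoxidation (Ti(OiPr)4, diethyl (2R,3R)-tartrate, tBuOOH, 4 Å sieves, CH2Cl2, −20 °C) is hydroxyl-directed, so it touches neither the other alkene nor the allylsilane, and gives (2S,3S)-epoxy alcohol F9; TBSCl/imidazole gives epoxy silyl ether F10. MeAlCl2 (CH2Cl2, −78 °C) then triggers the allylsilane-terminated bicyclisation to hydroxy silyl ether F11 (3β-OH, 4α-CH2OTBS, trans-decalin, 8(17)-alkene). Barton–McCombie deoxygenation through phenyl thionocarbonate F12 (PhOC(S)Cl, DMAP; then Bu3SnH, AIBN, toluene, 80 °C) gives silyl ether F13, and TBAF gives primary alcohol F14. TEMPO/PhI(OAc)2 in wet MeCN gives acid F15, and TMSCHN2 (MeOH/toluene) gives 22. This costs eleven operations in place of three.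

Step 6 (carbocupration and alkylation of the alkenylcopper next to a free alkoxide). The fallback sets out from 9 (with 4) and comes back at 12, making the C9–C11 bond by palladium-catalysed cross-coupling instead of SN2 alkylation. Protect 9 as silyl ether F1 (TBSCl, imidazole). Run the same syn-carbocupration with TMSCH2Cu·MgBrCl but quench the alkenylcopper with iodine to give alkenyl iodide F2. Convert 4 into alkylzinc iodide F3 (zinc dust, LiCl, THF) and couple it with F2 (Negishi, PdCl2(dppf), THF/DMA, rt) to silyl ether F4. TBAF/AcOH then gives 12.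

Step 10 (hydrazone formation at the hindered C3 ketone next to the ester may be slow or may close onto the ester). The fallback sets out from 20 and comes back at 22 by radical deoxygenation of the alcohol instead of hydrazone reduction. Reduce 20 with NaBH4 (MeOH, 0 °C; esters untouched) to 3β-alcohol F16. Acylate it with PhOC(S)Cl/pyridine/DMAP (no strong base, so no retro-aldol) to phenyl thionocarbonate F17. Bu3SnH/AIBN (toluene, 80 °C) then gives 22.

Further compounds
F1 | step 6 | tert-butyl(dimethyl){[(2E)-2-methylhept-2-en-6-yn-1-yl]oxy}silane | C#CCC/C=C(\C)CO[Si](C)(C)C(C)(C)C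
F2 | step 6 | tert-butyl{[(2E,6Z)-7-iodo-2-methyl-6-[(trimethylsilyl)methyl]hepta-2,6-dien-1-yl]oxy}dimethylsilane | CC(C)(C)[Si](C)(C)OC/C(C)=C/CC/C(C[Si](C)(C)C)=C/I
F3 | step 6 | [(3S)-5-methoxy-3-methyl-5-oxopentyl]zinc iodide | I[Zn]CC[C@@H](C)CC(=O)OC
F4 | step 6 | methyl (3R,6Z,10E)-12-{[tert-butyl(dimethyl)silyl]oxy}-3,11-dimethyl-7-[(trimethylsilyl)methyl]dodeca-6,10-dienoate | CC(C)(C)[Si](C)(C)OC/C(C)=C/CC/C(C[Si](C)(C)C)=C/CC[C@@H](C)CC(=O)OC
F5 | step 9 | methyl (3R,6Z,10E)-14-(tert-butylimino)-3,11-dimethyl-7-[(trimethylsilyl)methyl]tetradeca-6,10-dienoate | CC(C)(C)N=CCC/C(C)=C/CC/C(C[Si](C)(C)C)=C/CC[C@@H](C)CC(=O)OC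
F6 | step 9 | methyl (3R,6Z,10E)-3,11-dimethyl-14-oxo-7-[(trimethylsilyl)methyl]tetradeca-6,10-dienoate | O=CCC/C(C)=C/CC/C(C[Si](C)(C)C)=C/CC[C@@H](C)CC(=O)OC
F7 | step 9 | methyl (3R,6Z,10E,14E)-3,11,15-trimethyl-16-oxo-7-[(trimethylsilyl)methyl]hexadeca-6,10,14-trienoate | O=C/C(C)=C/CC/C(C)=C/CC/C(C[Si](C)(C)C)=C/CC[C@@H](C)CC(=O)OC
F8 | step 9 | methyl (3R,6Z,10E,14E)-16-hydroxy-3,11,15-trimethyl-7-[(trimethylsilyl)methyl]hexadeca-6,10,14-trienoate | OC/C(C)=C/CC/C(C)=C/CC/C(C[Si](C)(C)C)=C/CC[C@@H](C)CC(=O)OC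
F9 | step 9 | methyl (3R,6Z,10E)-13-[(2S,3S)-3-(hydroxymethyl)-3-methyloxiran-2-yl]-3,11-dimethyl-7-[(trimethylsilyl)methyl]trideca-6,10-dienoate | OC[C@]1(C)O[C@H]1CC/C(C)=C/CC/C(C[Si](C)(C)C)=C/CC[C@@H](C)CC(=O)OC
F10 | step 9 | tert-butyldimethylsilyl ether of F9 | CC(C)(C)[Si](C)(C)OC[C@]1(C)O[C@H]1CC/C(C)=C/CC/C(C[Si](C)(C)C)=C/CC[C@@H](C)CC(=O)OC
F11 | step 9 | methyl (13R)-18-[(tert-butyldimethylsilyl)oxy]-3β-hydroxylabd-8(17)-en-15-oate | C=C1CC[C@@H]2[C@](C)(CC[C@H](O)[C@@]2(C)CO[Si](C)(C)C(C)(C)C)[C@H]1CC[C@@H](C)CC(=O)OC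
F12 | step 9 | methyl (13R)-18-[(tert-butyldimethylsilyl)oxy]-3β-[(phenoxycarbonothioyl)oxy]labd-8(17)-en-15-oate | C=C1CC[C@@H]2[C@](C)(CC[C@H](OC(=S)Oc3ccccc3)[C@@]2(C)CO[Si](C)(C)C(C)(C)C)[C@H]1CC[C@@H](C)CC(=O)OC
F13 | step 9 | methyl (13R)-18-[(tert-butyldimethylsilyl)oxy]labd-8(17)-en-15-oate | C=C1CC[C@@H]2[C@](C)(CCC[C@@]2(C)CO[Si](C)(C)C(C)(C)C)[C@H]1CC[C@@H](C)CC(=O)OC
F14 | step 9 | methyl (13R)-18-hydroxylabd-8(17)-en-15-oate | C=C1CC[C@@H]2[C@](C)(CCC[C@@]2(C)CO)[C@H]1CC[C@@H](C)CC(=O)OC
F15 | step 9 | (13R)-15-methoxy-15-oxolabd-8(17)-en-18-oic acid | C=C1CC[C@@H]2[C@](C)(CCC[C@@]2(C)C(=O)O)[C@H]1CC[C@@H](C)CC(=O)OC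
F16 | step 10 | dimethyl (13R)-3β-hydroxylabd-8(17)-ene-15,18-dioate | C=C1CC[C@@H]2[C@](C)(CC[C@H](O)[C@@]2(C)C(=O)OC)[C@H]1CC[C@@H](C)CC(=O)OC
F17 | step 10 | dimethyl (13R)-3β-[(phenoxycarbonothioyl)oxy]labd-8(17)-ene-15,18-dioate | C=C1CC[C@@H]2[C@](C)(CC[C@H](OC(=S)Oc3ccccc3)[C@@]2(C)C(=O)OC)[C@H]1CC[C@@H](C)CC(=O)OC
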